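The ten-membered ring (C1–C10) is disconnected at C2–C3, the sp3–sp3 bond whose carbons are each allylic to one of the two cis ring alkenes (C1=C10 and C4=C5). This lets C2 act as a phenylsulfonyl-stabilised allyl anion and C3 as a primary allylic bromide, so a single intramolecular SN2 alkylation closes the carbocycle with both alkene geometries preset. The precursor is an acyclic (Z,Z)-bromo sulfone that already holds the C6–C9 stereotetrad, with O6 and O12 as silyl ethers removable together, O8 as PMB, O9 as TBS and O14 as TBDPS, so that lactonisation and the two different acylations can later be carried out unambiguously.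

Key step: step 24

Remark: atom numbers refer to the germacrane skeleton of 51 (ring C1–C10; C14 on C10; C15 on C4; lactone C6–O–C12(=O)–C11(=C13)–C7); C2 of 39 is assumed to form as a mixture of epimers, which is immaterial because step 25 removes the sulfonyl group.

Step 1
Reactants: 1 2-butyne-1,4-diol
Product: 2 4-[(tert-butyldiphenylsilyl)oxy]but-2-yn-1-ol
Conditions: 1 (3 equiv), NaH (1 equiv), THF, 0 °C; t-BuPh2SiCl (1 equiv), 0 °C → rt
Reagents that add atoms: tert-butyl(chloro)diphenylsilane, CC(C)(C)[Si](Cl)(c1ccccc1)c1ccccc1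
Why: O-silylation of the monosodium alkoxide of a symmetric diol used in excess should stop at the mono ether, which distinguishes the future C14 oxygen from the future C2 terminus.

Step 2
Reactants: 2 4-[(tert-butyldiphenylsilyl)oxy]but-2-yn-1-ol
Product: 4 (Z)-4-[(tert-butyldiphenylsilyl)oxy]-3-iodobut-2-en-1-ol, via cyclic alkenylaluminate 3 (not isolated)
Conditions: NaAlH2(OCH2CH2OMe)2, THF, 0 °C; EtOAc; I2, −78 °C → 0 °C
Reagents that add atoms: iodine, II
Why: Hydroxyl-directed trans-hydroalumination of the propargylic alcohol places hydride on the proximal and aluminium on the distal alkyne carbon in a five-membered chelate, and iodinolysis with retention should give the Z vinyl iodide with iodine on the future C10 and cis to the future C2 arm, the low temperature guarding against β-elimination of the silyloxy group.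

Step 3
Reactants: 4 (Z)-4-[(tert-butyldiphenylsilyl)oxy]-3-iodobut-2-en-1-ol
Product: 5 (Z)-tert-butyl{[2-iodo-4-(phenylsulfanyl)but-2-en-1-yl]oxy}diphenylsilane
Conditions: PhSSPh, PBu3, THF, 0 °C → rt
Reagents that add atoms: diphenyl disulfide, c1ccc(SSc2ccccc2)cc1
Why: Phosphine–disulfide thioetherification (Hata reaction) activates the primary allylic alcohol as an alkoxyphosphonium ion that thiophenolate displaces by SN2, which installs the sulfur of the later C2 sulfone without touching the vinyl iodide.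

Step 4
Reactants: 6 prop-2-yn-1-ol
Product: 8 (Z)-3-iodo-2-methylprop-2-en-1-ol, via cyclic alkenylmagnesium alkoxide 7 (not isolated)
Conditions: MeMgBr (2.5 equiv), CuI (cat.), Et2O, −10 °C → rt; I2, −40 °C → rt
Reagents that add atoms: methylmagnesium bromide, C[Mg]Br; iodine, II
Why: Copper-catalysed alkoxide-directed anti-carbomagnesiation puts the methyl group (C15) on the internal carbon (C4) and magnesium on the terminal carbon (C5) cis to the CH2O arm (C3), and iodinolysis with retention fixes the Z geometry needed for C4=C5.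

Step 5
Reactants: 8 (Z)-3-iodo-2-methylprop-2-en-1-ol
Product: 9 (Z)-3-iodo-2-methylprop-2-en-1-yl 2,2-dimethylpropanoate
Conditions: t-BuCOCl, pyridine, CH2Cl2, 0 °C
Reagents that add atoms: pivaloyl chloride, CC(C)(C)C(=O)Cl
Why: Acylation of the primary alcohol gives an ester that survives the chromium-mediated coupling and can later be removed reductively in the presence of silyl and PMB ethers.

Step 6
Reactants: 10 2-hydroxy-2-methylpropanoic acid
Product: 11 triethylsilyl 2-methyl-2-[(triethylsilyl)oxy]propanoate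
Conditions: Et3SiCl (2.2 equiv), imidazole, CH2Cl2, 0 °C → rt
Reagents that add atoms: chlorotriethylsilane, CC[Si](Cl)(CC)CC
Why: Imidazole-promoted silylation covers both the carboxylic acid and the tertiary alcohol, which masks the hydroxyl for the later esterification.

Step 7
Reactants: 11 triethylsilyl 2-methyl-2-[(triethylsilyl)oxy]propanoate
Product: 12 2-methyl-2-[(triethylsilyl)oxy]propanoyl chloride
Conditions: (COCl)2, DMF (cat.), CH2Cl2, 0 °C → rt
Reagents that add atoms: oxalyl chloride, O=C(Cl)C(=O)Cl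
Why: Vilsmeier-type activation converts a silyl ester directly into the acid chloride under neutral conditions that leave the tertiary silyl ether in place.

Step 8
Reactants: 13 dimethyl (S)-malate; 14 allyl bromide
Product: 16 dimethyl (2S,3R)-2-hydroxy-3-(prop-2-en-1-yl)butanedioate, via dilithium alkoxide enolate 15 (not isolated)
Conditions: LiN(iPr)2 (2.2 equiv), THF, −78 → −20 °C; 14, −78 → −10 °C
Reagents that add atoms: none
Why: Fráter–Seebach alkylation, in which the dilithium alkoxide enolate is allylated on the face anti to the alkoxide, sets C7 with the C11/O8 anti relationship of the target while C8 comes from the chiral pool.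

Step 9
Reactants: 16 dimethyl (2S,3R)-2-hydroxy-3-(prop-2-en-1-yl)butanedioate
Product: 17 (2S,3S)-3-(prop-2-en-1-yl)butane-1,2,4-triol
Conditions: LiAlH4, THF, 0 °C → reflux
Reagents that add atoms: none
Why: Hydride reduction of both esters gives the triol without affecting the two stereocentres or the terminal alkene.

Step 10
Reactants: 17 (2S,3S)-3-(prop-2-en-1-yl)butane-1,2,4-triol
Product: 18 [(2S,4S,5S)-2-(4-methoxyphenyl)-5-(prop-2-en-1-yl)-1,3-dioxan-4-yl]methanol
Conditions: 4-MeOC6H4CH(OMe)2, CSA (cat.), CH2Cl2, rt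
Reagents that add atoms: 4-methoxybenzaldehyde dimethyl acetal, COC(OC)c1ccc(OC)cc1
Why: Acid-catalysed transacetalisation under equilibrating conditions should favour the six-membered 1,3-dioxane across O8 and O6 with aryl, C9 and allyl groups all equatorial (acetal centre set thermodynamically), which leaves only the C9 hydroxyl free.

Step 11
Reactants: 18 [(2S,4S,5S)-2-(4-methoxyphenyl)-5-(prop-2-en-1-yl)-1,3-dioxan-4-yl]methanol
Product: 19 (2S,4S,5S)-2-(4-methoxyphenyl)-5-(prop-2-en-1-yl)-1,3-dioxane-4-carbaldehyde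
Conditions: Dess–Martin periodinane, NaHCO3, CH2Cl2, 0 °C → rt
Reagents that add atoms: none
Why: Buffered hypervalent-iodine oxidation gives the α-alkoxy aldehyde without epimerising C8.

Step 12
Reactants: 19 (2S,4S,5S)-2-(4-methoxyphenyl)-5-(prop-2-en-1-yl)-1,3-dioxane-4-carbaldehyde; 5 (Z)-tert-butyl{[2-iodo-4-(phenylsulfanyl)but-2-en-1-yl]oxy}diphenylsilane
Product: 22 (1S,2Z)-2-{[(tert-butyldiphenylsilyl)oxy]methyl}-1-[(2S,4S,5S)-2-(4-methoxyphenyl)-5-(prop-2-en-1-yl)-1,3-dioxan-4-yl]-4-(phenylsulfanyl)but-2-en-1-ol, via alkenyllithium 20 (not isolated), via alkenylmagnesium bromide 21 (not isolated)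
Conditions: 5, t-BuLi (2 equiv), Et2O, −78 °C; MgBr2·OEt2, −78 °C; 19, CH2Cl2, −78 °C
Reagents that add atoms: none
Why: Cram-chelate addition of an alkenylmagnesium reagent, in which magnesium bridges the aldehyde oxygen and the ring oxygen O8 so that the alkenyl group should add to the face away from the C7 ring carbon, sets C9 with O8/O9 syn (9S) while retention of the vinyl geometry places C9 cis to C2.

Step 13
Reactants: 22 C9 allylic alcohol
Product: 23 O9 TBS ether of 22
Conditions: t-BuMe2SiOTf, 2,6-lutidine, CH2Cl2, −78 °C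
Reagents that add atoms: tert-butyldimethylsilyl trifluoromethanesulfonate, CC(C)(C)[Si](C)(C)OS(=O)(=O)C(F)(F)F
Why: Silyl triflate with a hindered base silylates the congested secondary allylic alcohol at low temperature without opening the aryl acetal.

Step 14
Reactants: 23 O9 TBS ether of 22
Product: 25 C2 phenyl sulfone (23 with SPh oxidised to SO2Ph), via allylic sulfoxide 24 (not isolated)
Conditions: (NH4)6Mo7O24·4H2O (cat.), 30% H2O2, EtOH, 0 °C → rt
Reagents that add atoms: hydrogen peroxide, OO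
Why: Molybdate-catalysed peroxide oxidation takes the sulfide through the sulfoxide to the sulfone much faster than it epoxidises alkenes, and working cold limits [2,3]-sigmatropic equilibration of the transient allylic sulfoxide.

Step 15
Reactants: 25 C2 phenyl sulfone
Product: 27 C12 aldehyde (allyl group of 25 cut to CH2CHO), via vicinal diol 26 (not isolated)
Conditions: OsO4 (cat.), NMO, acetone/H2O, rt; NaIO4, THF/pH 7 buffer, 0 °C
Reagents that add atoms: N-methylmorpholine N-oxide, C[N+]1([O-])CCOCC1; water, O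
Why: Catalytic dihydroxylation and periodate cleavage (Lemieux–Johnson sequence) should cut only the unhindered monosubstituted alkene, because the trisubstituted C1=C10 alkene is deactivated by the sulfonylmethyl group and two oxygen-bearing allylic carbons and is sterically shielded, and the transient carbinol centre of 26 is destroyed in the cleavage.

Step 16
Reactants: 27 C12 aldehyde
Product: 28 C12 primary alcohol
Conditions: NaBH4, MeOH, 0 °C
Reagents that add atoms: none
Why: Borohydride reduction of the aldehyde is chemoselective in the presence of the sulfone, acetal and silyl ethers.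

Step 17
Reactants: 28 C12 primary alcohol
Product: 29 C12 OTBS ether (sulfone acetal)
Conditions: t-BuMe2SiCl, imidazole, CH2Cl2, rt
Reagents that add atoms: tert-butyl(chloro)dimethylsilane, CC(C)(C)[Si](C)(C)Cl
Why: Imidazole-promoted silylation of the primary alcohol gives an ether that withstands the aluminium hydride step and is later removed together with the O6 silyl group.

Step 18
Reactants: 29 C12 OTBS ether (sulfone acetal)
Product: 30 acyclic sulfone alcohol (C2 SO2Ph; C14 OTBDPS; O9 TBS; O8 PMB; C12 OTBS; C6 primary OH)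
Conditions: iBu2AlH, CH2Cl2, −78 → 0 °C
Reagents that add atoms: none
Why: Reductive opening of the p-methoxybenzylidene acetal, in which the aluminium hydride coordinates the less hindered primary oxygen O6 and reduces the resulting oxocarbenium ion, should leave the PMB group on the secondary O8 and release C6 as a primary alcohol.

Step 19
Reactants: 30 acyclic sulfone alcohol
Product: 31 C6 aldehyde
Conditions: Dess–Martin periodinane, NaHCO3, CH2Cl2, 0 °C
Reagents that add atoms: none
Why: Buffered hypervalent-iodine oxidation gives the α-branched aldehyde without epimerising C7 or eliminating the β-OPMB group.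

Step 20
Reactants: 31 C6 aldehyde; 9 (Z)-3-iodo-2-methylprop-2-en-1-yl 2,2-dimethylpropanoate
Product: 33 C6 allylic alcohol (6R; Z-C4=C5; C3 pivalate), via alkenylchromium dichloride 32 (not isolated)
Conditions: 9, CrCl2 (5 equiv), NiCl2 (cat.), DMSO, rt
Reagents that add atoms: none
Why: Nozaki–Hiyama–Kishi coupling adds the alkenylchromium species to the aldehyde without deprotonating the allylic sulfone or attacking the pivalate, and Felkin–Anh attack anti to the C8 branch, reinforced by the 1,3-anti preference of the β-OPMB group, should set C6 with O6 syn to C11 while the Z geometry of C4=C5 is retained.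

Step 21
Reactants: 33 C6 allylic alcohol
Product: 34 O6 TES ether of 33
Conditions: Et3SiOTf, 2,6-lutidine, CH2Cl2, −78 °C
Reagents that add atoms: triethylsilyl trifluoromethanesulfonate, CC[Si](CC)(CC)OS(=O)(=O)C(F)(F)F
Why: Silyl triflate silylation protects the hindered secondary allylic alcohol with a group that can later be removed together with the primary TBS ether at O12 while the TBS ether at O9 stays.

Step 22
Reactants: 34 O6 TES ether of 33
Product: 35 C3 allylic alcohol
Conditions: iBu2AlH, CH2Cl2, −78 °C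
Reagents that add atoms: none
Why: Reductive cleavage of the pivalate at low temperature frees the C3 hydroxyl without touching the silyl ethers, the PMB ether or the sulfone.

Step 23
Reactants: 35 C3 allylic alcohol
Product: 37 (Z,Z)-bromo sulfone precursor (C3 Br; C2 SO2Ph; O6 TES; C12 OTBS; O8 PMB; O9 TBS; C14 OTBDPS), via allylic mesylate 36 (not isolated)
Conditions: MsCl, Et3N, CH2Cl2, −40 °C; LiBr, THF, 0 °C
Reagents that add atoms: lithium bromide, [Li+].[Br-]
Why: Mesylation followed by Finkelstein-type SN2 displacement at the primary allylic carbon should give the bromide without allylic transposition or loss of the Z geometry.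

Step 24
Reactants: 37 (Z,Z)-bromo sulfone precursor
Product: 39 ten-membered cyclic sulfone (SO2Ph on C2; C2 epimers), via potassium sulfonyl carbanion 38 (not isolated)
Conditions: KN(SiMe3)2 (1.5 equiv), THF, −78 → 0 °C, slow addition of 37 to 0.002 M
Reagents that add atoms: none
Why: KN(SiMe3)2 removes the C2 proton flanked by the sulfonyl group and the C1=C10 alkene, and the resulting α-sulfonyl allyl anion 38 displaces bromide from the primary allylic C3 in an intramolecular SN2 alkylation that forges C2–C3. The closest known reaction type is the cyclisation of sulfone- or sulfide-stabilised allylic carbanions onto allylic halides used to build ten-membered germacrane rings. The ring closes in a 10-exo-tet mode, helped by the two preset Z alkenes, which fold the chain so that C2 and C3 approach each other. The only new stereocentre is C2, which is not controlled and need not be because the sulfonyl group is removed in step 25, while C6–C9 and both alkene geometries are untouched. The step needs alkylation at C2 (α) not C10 (γ) and SN2 not SN2′ attack: sulfonyl-stabilised allyl anions alkylate at the α-carbon, C10 is fully substituted and shielded by the C9 and C14 silyl ethers, and attack at C5 would require a strained eight-membered ring at a hindered trisubstituted terminus. Intermolecular alkylation is suppressed by slow addition into dilute base.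

Step 25
Reactants: 39 ten-membered cyclic sulfone
Product: 40 (1(10)Z,4Z)-cyclodecadiene (O6 TES; C12 OTBS; O8 PMB; O9 TBS; C14 OTBDPS)
Conditions: PdCl2(dppp) (cat.), LiBHEt3, THF, 0 °C
Reagents that add atoms: none
Why: Palladium-catalysed hydride desulfonylation, in which zerovalent palladium ionises the allylic sulfone to a π-allyl complex and hydride attacks the less substituted terminus C2, should keep the C1=C10 alkene in place and cis and converge both C2 epimers on one product.

Step 26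
Reactants: 40 (1(10)Z,4Z)-cyclodecadiene
Product: 41 C6/C12 diol
Conditions: HF·pyridine, pyridine, THF, 0 °C → rt
Reagents that add atoms: none
Why: Buffered fluoride desilylation removes the secondary TES and primary TBS ethers, which are far more labile than the hindered secondary TBS ether at O9 and the primary TBDPS ether at O14.

Step 27
Reactants: 41 C6/C12 diol
Product: 43 trans-fused γ-lactone (6,12-olide), via lactol 42 (not isolated)
Conditions: TEMPO (cat.), PhI(OAc)2, CH2Cl2, rt
Reagents that add atoms: none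
Why: TEMPO-catalysed oxidative lactonisation oxidises the primary C12 alcohol selectively, the aldehyde is trapped by the C6 hydroxyl as a five-membered lactol and this is oxidised on to the lactone with C6 and C7 unchanged.

Step 28
Reactants: 43 trans-fused γ-lactone
Product: 46 α-methylene lactone (C11=C13), via Mannich base 44 (not isolated), via trimethylammonium iodide 45 (not isolated)
Conditions: LiN(iPr)2, THF, −78 °C; CH2=NMe2+ I−, −78 °C → rt; MeI, MeOH, rt; NaHCO3 (aq), CH2Cl2, rt
Reagents that add atoms: N,N-dimethylmethyleneiminium iodide (Eschenmoser's salt), C=[N+](C)C.[I-]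
Why: Kinetic enolisation of the lactone at C11, Mannich reaction with Eschenmoser's salt, N-methylation and base-induced elimination of trimethylamine make up the standard α-methylenation of γ-lactones, in which the transient C11 stereocentre disappears and only ether protecting groups are present.

Step 29
Reactants: 46 α-methylene lactone
Product: 47 C9 alcohol (O8 PMB; C14 OTBDPS)
Conditions: CSA (cat.), MeOH/CH2Cl2, 0 °C → rt
Reagents that add atoms: none
Why: Acid-catalysed methanolysis cleaves a TBS ether much faster than a TBDPS ether, so the C9 hydroxyl should be released while O14 stays protected and the PMB ether and lactone are unaffected.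

Step 30
Reactants: 47 C9 alcohol; 12 2-methyl-2-[(triethylsilyl)oxy]propanoyl chloride
Product: 48 C9 2-methyl-2-[(triethylsilyl)oxy]propanoate
Conditions: 12, DMAP, Et3N, CH2Cl2, rt
Reagents that add atoms: none
Why: DMAP-catalysed acylation with an acid chloride that has no α-hydrogen installs the hindered protected 2-hydroxyisobutyrate on the only free hydroxyl.

Step 31
Reactants: 48 C9 2-methyl-2-[(triethylsilyl)oxy]propanoate
Product: 49 C8 alcohol
Conditions: DDQ, CH2Cl2/pH 7 buffer, 0 °C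
Reagents that add atoms: none
Why: Oxidative cleavage of the PMB ether by DDQ runs under neutral conditions that spare the α-methylene lactone and the diene and give the hindered C9 acyl group no opportunity to migrate.

Step 32
Reactants: 49 C8 alcohol
Product: 50 C8 2-methylpropanoate (C14 OTBDPS; tertiary OTES)
Conditions: (iPrCO)2O, DMAP, Et3N, CH2Cl2, 0 °C → rt
Reagents that add atoms: 2-methylpropanoic anhydride, CC(C)C(=O)OC(=O)C(C)C
Why: DMAP-catalysed acylation of the remaining secondary alcohol installs the isobutyrate while the tertiary oxygen is still silylated.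

Step 33
Reactants: 50 C8 2-methylpropanoate
Product: 51 CNP0220567.2 (6R,7S,8S,9S; 1(10)Z,4Z)
Conditions: HF·pyridine, THF, rt
Reagents that add atoms: none
Why: Fluoride-mediated desilylation under mildly acidic conditions removes the primary TBDPS ether and the tertiary TES ether while the α-methylene lactone and both esters remain intact.

Compound list
1 | 2-butyne-1,4-diol | OCC#CCO | starting material
2 | 4-[(tert-butyldiphenylsilyl)oxy]but-2-yn-1-ol | OCC#CCO[Si](c1ccccc1)(c1ccccc1)C(C)(C)C | intermediate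
3 | cyclic alkenylaluminate (sodium salt; not isolated) | [Na+].COCCO[Al-]1(OCCOC)OCC=C1CO[Si](c2ccccc2)(c2ccccc2)C(C)(C)C | intermediate
4 | (Z)-4-[(tert-butyldiphenylsilyl)oxy]-3-iodobut-2-en-1-ol | OC/C=C(\I)CO[Si](c1ccccc1)(c1ccccc1)C(C)(C)C | intermediate
5 | (Z)-tert-butyl{[2-iodo-4-(phenylsulfanyl)but-2-en-1-yl]oxy}diphenylsilane | I/C(CO[Si](c1ccccc1)(c1ccccc1)C(C)(C)C)=C\CSc1ccccc1 | intermediate
6 | prop-2-yn-1-ol | C#CCO | starting material
7 | cyclic alkenylmagnesium alkoxide (4-methyl-2,5-dihydro-1,2-oxamagnesole; not isolated) | CC1=C[Mg]OC1 | intermediate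
8 | (Z)-3-iodo-2-methylprop-2-en-1-ol | OC/C(C)=C\I | intermediate
9 | (Z)-3-iodo-2-methylprop-2-en-1-yl 2,2-dimethylpropanoate | CC(C)(C)C(=O)OC/C(C)=C\I | intermediate
10 | 2-hydroxy-2-methylpropanoic acid | CC(C)(O)C(=O)O | starting material
11 | triethylsilyl 2-methyl-2-[(triethylsilyl)oxy]propanoate | CC[Si](CC)(CC)OC(C)(C)C(=O)O[Si](CC)(CC)CC | intermediate
12 | 2-methyl-2-[(triethylsilyl)oxy]propanoyl chloride | CC[Si](CC)(CC)OC(C)(C)C(Cl)=O | intermediate
13 | dimethyl (S)-malate | COC(=O)C[C@H](O)C(=O)OC | starting material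
14 | allyl bromide | C=CCBr | starting material
15 | dilithium alkoxide enolate of 13 (not isolated) | [Li+].[Li+].COC(=O)[C@@H]([O-])C=C([O-])OC | intermediate
16 | dimethyl (2S,3R)-2-hydroxy-3-(prop-2-en-1-yl)butanedioate | COC(=O)[C@@H](O)[C@@H](CC=C)C(=O)OC | intermediate
17 | (2S,3S)-3-(prop-2-en-1-yl)butane-1,2,4-triol | OC[C@@H](O)[C@@H](CC=C)CO | intermediate
18 | [(2S,4S,5S)-2-(4-methoxyphenyl)-5-(prop-2-en-1-yl)-1,3-dioxan-4-yl]methanol | OC[C@H]1O[C@@H](c2ccc(OC)cc2)OC[C@@H]1CC=C | intermediate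
19 | (2S,4S,5S)-2-(4-methoxyphenyl)-5-(prop-2-en-1-yl)-1,3-dioxane-4-carbaldehyde | O=C[C@H]1O[C@@H](c2ccc(OC)cc2)OC[C@@H]1CC=C | intermediate
20 | alkenyllithium from 5 (not isolated) | [Li]/C(CO[Si](c3ccccc3)(c4ccccc4)C(C)(C)C)=C\CSc6ccccc6 | intermediate
21 | alkenylmagnesium bromide from 5 (not isolated) | Br[Mg]/C(CO[Si](c3ccccc3)(c4ccccc4)C(C)(C)C)=C\CSc6ccccc6 | intermediate
22 | (1S,2Z)-2-{[(tert-butyldiphenylsilyl)oxy]methyl}-1-[(2S,4S,5S)-2-(4-methoxyphenyl)-5-(prop-2-en-1-yl)-1,3-dioxan-4-yl]-4-(phenylsulfanyl)but-2-en-1-ol (C9 alcohol; O8/O9 syn) | c6ccccc6SC/C=C(/CO[Si](c3ccccc3)(c4ccccc4)C(C)(C)C)[C@H](O)[C@H]1O[C@@H](c5ccc(OC)cc5)OC[C@@H]1CC=C | intermediate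
23 | O9 TBS ether of 22 | c6ccccc6SC/C=C(/CO[Si](c3ccccc3)(c4ccccc4)C(C)(C)C)[C@H](O[Si](C)(C)C(C)(C)C)[C@H]1O[C@@H](c5ccc(OC)cc5)OC[C@@H]1CC=C | intermediate
24 | allylic sulfoxide of 23 (sulfur epimers; not isolated) | c6ccccc6S(=O)C/C=C(/CO[Si](c3ccccc3)(c4ccccc4)C(C)(C)C)[C@H](O[Si](C)(C)C(C)(C)C)[C@H]1O[C@@H](c5ccc(OC)cc5)OC[C@@H]1CC=C | intermediate
25 | C2 phenyl sulfone (allyl group intact) | O=S(=O)(c6ccccc6)C/C=C(/CO[Si](c3ccccc3)(c4ccccc4)C(C)(C)C)[C@H](O[Si](C)(C)C(C)(C)C)[C@H]1O[C@@H](c5ccc(OC)cc5)OC[C@@H]1CC=C | intermediate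
26 | vicinal diol from the allyl group of 25 (carbinol epimers; not isolated) | O=S(=O)(c6ccccc6)C/C=C(/CO[Si](c3ccccc3)(c4ccccc4)C(C)(C)C)[C@H](O[Si](C)(C)C(C)(C)C)[C@H]1O[C@@H](c5ccc(OC)cc5)OC[C@@H]1CC(O)CO | intermediate
27 | C12 aldehyde | O=S(=O)(c6ccccc6)C/C=C(/CO[Si](c3ccccc3)(c4ccccc4)C(C)(C)C)[C@H](O[Si](C)(C)C(C)(C)C)[C@H]1O[C@@H](c5ccc(OC)cc5)OC[C@@H]1CC=O | intermediate
28 | C12 primary alcohol | O=S(=O)(c6ccccc6)C/C=C(/CO[Si](c3ccccc3)(c4ccccc4)C(C)(C)C)[C@H](O[Si](C)(C)C(C)(C)C)[C@H]1O[C@@H](c5ccc(OC)cc5)OC[C@@H]1CCO | intermediate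
29 | C12 OTBS ether (sulfone acetal) | O=S(=O)(c6ccccc6)C/C=C(/CO[Si](c3ccccc3)(c4ccccc4)C(C)(C)C)[C@H](O[Si](C)(C)C(C)(C)C)[C@H]1O[C@@H](c5ccc(OC)cc5)OC[C@@H]1CCO[Si](C)(C)C(C)(C)C | intermediate
30 | acyclic sulfone alcohol (O8 PMB; C6 primary OH) | O=S(=O)(c6ccccc6)C/C=C(/CO[Si](c3ccccc3)(c4ccccc4)C(C)(C)C)[C@H](O[Si](C)(C)C(C)(C)C)[C@@H](OCc5ccc(OC)cc5)[C@@H](CCO[Si](C)(C)C(C)(C)C)CO | intermediate
31 | C6 aldehyde | O=S(=O)(c6ccccc6)C/C=C(/CO[Si](c3ccccc3)(c4ccccc4)C(C)(C)C)[C@H](O[Si](C)(C)C(C)(C)C)[C@@H](OCc5ccc(OC)cc5)[C@@H](CCO[Si](C)(C)C(C)(C)C)C=O | intermediate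
32 | alkenylchromium dichloride from 9 (not isolated) | Cl[Cr](Cl)/C=C(/C)COC(=O)C(C)(C)C | intermediate
33 | C6 allylic alcohol (6R; Z-C4=C5; C3 pivalate) | O=S(=O)(c6ccccc6)C/C=C(/CO[Si](c3ccccc3)(c4ccccc4)C(C)(C)C)[C@H](O[Si](C)(C)C(C)(C)C)[C@@H](OCc5ccc(OC)cc5)[C@@H](CCO[Si](C)(C)C(C)(C)C)[C@H](O)/C=C(/C)COC(=O)C(C)(C)C | intermediate
34 | O6 TES ether of 33 | O=S(=O)(c6ccccc6)C/C=C(/CO[Si](c3ccccc3)(c4ccccc4)C(C)(C)C)[C@H](O[Si](C)(C)C(C)(C)C)[C@@H](OCc5ccc(OC)cc5)[C@@H](CCO[Si](C)(C)C(C)(C)C)[C@H](O[Si](CC)(CC)CC)/C=C(/C)COC(=O)C(C)(C)C | intermediate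
35 | C3 allylic alcohol | O=S(=O)(c6ccccc6)C/C=C(/CO[Si](c3ccccc3)(c4ccccc4)C(C)(C)C)[C@H](O[Si](C)(C)C(C)(C)C)[C@@H](OCc5ccc(OC)cc5)[C@@H](CCO[Si](C)(C)C(C)(C)C)[C@H](O[Si](CC)(CC)CC)/C=C(/C)CO | intermediate
36 | C3 allylic mesylate (not isolated) | O=S(=O)(c6ccccc6)C/C=C(/CO[Si](c3ccccc3)(c4ccccc4)C(C)(C)C)[C@H](O[Si](C)(C)C(C)(C)C)[C@@H](OCc5ccc(OC)cc5)[C@@H](CCO[Si](C)(C)C(C)(C)C)[C@H](O[Si](CC)(CC)CC)/C=C(/C)COS(C)(=O)=O | intermediate
37 | (Z,Z)-bromo sulfone precursor (C3 Br; C2 SO2Ph; O6 TES; C12 OTBS; O8 PMB; O9 TBS; C14 OTBDPS) | O=S(=O)(c6ccccc6)C/C=C(/CO[Si](c3ccccc3)(c4ccccc4)C(C)(C)C)[C@H](O[Si](C)(C)C(C)(C)C)[C@@H](OCc5ccc(OC)cc5)[C@@H](CCO[Si](C)(C)C(C)(C)C)[C@H](O[Si](CC)(CC)CC)/C=C(/C)CBr | intermediate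
38 | potassium sulfonyl carbanion of 37 (not isolated) | [K+].O=S(=O)(c6ccccc6)[CH-]/C=C(/CO[Si](c3ccccc3)(c4ccccc4)C(C)(C)C)[C@H](O[Si](C)(C)C(C)(C)C)[C@@H](OCc5ccc(OC)cc5)[C@@H](CCO[Si](C)(C)C(C)(C)C)[C@H](O[Si](CC)(CC)CC)/C=C(/C)CBr | intermediate
39 | ten-membered cyclic sulfone (SO2Ph on C2; C2 epimers) | O=S(=O)(c6ccccc6)C1/C=C(/CO[Si](c3ccccc3)(c4ccccc4)C(C)(C)C)[C@H](O[Si](C)(C)C(C)(C)C)[C@@H](OCc5ccc(OC)cc5)[C@@H](CCO[Si](C)(C)C(C)(C)C)[C@H](O[Si](CC)(CC)CC)/C=C(/C)C1 | intermediate
40 | (1(10)Z,4Z)-cyclodecadiene (O6 TES; C12 OTBS; O8 PMB; O9 TBS; C14 OTBDPS) | C1/C=C(/CO[Si](c3ccccc3)(c4ccccc4)C(C)(C)C)[C@H](O[Si](C)(C)C(C)(C)C)[C@@H](OCc5ccc(OC)cc5)[C@@H](CCO[Si](C)(C)C(C)(C)C)[C@H](O[Si](CC)(CC)CC)/C=C(/C)C1 | intermediate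
41 | C6/C12 diol | C1/C=C(/CO[Si](c3ccccc3)(c4ccccc4)C(C)(C)C)[C@H](O[Si](C)(C)C(C)(C)C)[C@@H](OCc5ccc(OC)cc5)[C@@H](CCO)[C@H](O)/C=C(/C)C1 | intermediate
42 | lactol (C12 epimers; not isolated) | C1/C=C(/CO[Si](c3ccccc3)(c4ccccc4)C(C)(C)C)[C@H](O[Si](C)(C)C(C)(C)C)[C@@H](OCc5ccc(OC)cc5)[C@H]2CC(O)O[C@@H]2/C=C(/C)C1 | intermediate
43 | trans-fused γ-lactone (6,12-olide; O8 PMB; O9 TBS; C14 OTBDPS) | C1/C=C(/CO[Si](c3ccccc3)(c4ccccc4)C(C)(C)C)[C@H](O[Si](C)(C)C(C)(C)C)[C@@H](OCc5ccc(OC)cc5)[C@H]2CC(=O)O[C@@H]2/C=C(/C)C1 | intermediate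
44 | Mannich base (C11 CH2NMe2; C11 epimers; not isolated) | C1/C=C(/CO[Si](c3ccccc3)(c4ccccc4)C(C)(C)C)[C@H](O[Si](C)(C)C(C)(C)C)[C@@H](OCc5ccc(OC)cc5)[C@H]2C(CN(C)C)C(=O)O[C@@H]2/C=C(/C)C1 | intermediate
45 | trimethylammonium iodide of 44 (not isolated) | C1/C=C(/CO[Si](c3ccccc3)(c4ccccc4)C(C)(C)C)[C@H](O[Si](C)(C)C(C)(C)C)[C@@H](OCc5ccc(OC)cc5)[C@H]2C(C[N+](C)(C)C)C(=O)O[C@@H]2/C=C(/C)C1.[I-] | intermediate
46 | α-methylene lactone (O8 PMB; O9 TBS; C14 OTBDPS) | C1/C=C(/CO[Si](c3ccccc3)(c4ccccc4)C(C)(C)C)[C@H](O[Si](C)(C)C(C)(C)C)[C@@H](OCc5ccc(OC)cc5)[C@H]2C(=C)C(=O)O[C@@H]2/C=C(/C)C1 | intermediate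
47 | C9 alcohol (O8 PMB; C14 OTBDPS) | C1/C=C(/CO[Si](c3ccccc3)(c4ccccc4)C(C)(C)C)[C@H](O)[C@@H](OCc5ccc(OC)cc5)[C@H]2C(=C)C(=O)O[C@@H]2/C=C(/C)C1 | intermediate
48 | C9 2-methyl-2-[(triethylsilyl)oxy]propanoate (O8 PMB) | C1/C=C(/CO[Si](c3ccccc3)(c4ccccc4)C(C)(C)C)[C@H](OC(=O)C(C)(C)O[Si](CC)(CC)CC)[C@@H](OCc5ccc(OC)cc5)[C@H]2C(=C)C(=O)O[C@@H]2/C=C(/C)C1 | intermediate
49 | C8 alcohol | C1/C=C(/CO[Si](c3ccccc3)(c4ccccc4)C(C)(C)C)[C@H](OC(=O)C(C)(C)O[Si](CC)(CC)CC)[C@@H](O)[C@H]2C(=C)C(=O)O[C@@H]2/C=C(/C)C1 | intermediate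
50 | C8 2-methylpropanoate (C14 OTBDPS; tertiary OTES) | C1/C=C(/CO[Si](c3ccccc3)(c4ccccc4)C(C)(C)C)[C@H](OC(=O)C(C)(C)O[Si](CC)(CC)CC)[C@@H](OC(=O)C(C)C)[C@H]2C(=C)C(=O)O[C@@H]2/C=C(/C)C1 | intermediate
51 | CNP0220567.2: (6R,7S,8S,9S; 1(10)Z,4Z)-14-hydroxy-9-(2-hydroxy-2-methylpropanoyloxy)-8-(2-methylpropanoyloxy)germacra-1(10),4,11(13)-trien-6,12-olide | C=C1C(=O)O[C@@H]2/C=C(/C)CC/C=C(/CO)[C@H](OC(=O)C(C)(C)O)[C@@H](OC(=O)C(C)C)[C@@H]12 | target

Total step count: 33. Longest linear sequence: 26 steps (steps 8–33, from 13 to 51).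

Steps most likely to fail:

(1) Step 24. Intermolecular alkylation (oligomerisation) or base-induced loss of HBr may outrun closure of the ten-membered ring. The fallback changes the ring-closing bond. It sets out from 29 and 8. Alcohol 8 is converted with CBr4/PPh3 into (Z)-3-bromo-1-iodo-2-methylprop-1-ene F1. The potassium anion of 29 (KN(SiMe3)2, THF, −78 °C) is alkylated with it to give the open-chain C2–C3 coupled vinyl iodide F2. The acetal is opened with iBu2AlH to the C6 primary alcohol F3, which Dess–Martin periodinane oxidises to the aldehyde F4. An intramolecular Nozaki–Hiyama–Kishi reaction (CrCl2, NiCl2 cat., DMSO/THF, high dilution) then closes the ring at C5–C6 to the macrocyclic C6 alcohol F5, with C6 set by Felkin–Anh addition. Silylation with Et3SiOTf/2,6-lutidine comes back to the route at 39.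

(2) Step 12. Facial selectivity at C9 may be poor if Felkin–Anh addition competes with the magnesium chelate. The fallback sets C9 by reduction instead of addition. It sets out from the crude mixture of 22 and its C9 epimer F6. Both are oxidised with Dess–Martin periodinane to the enone F7, which is reduced under Luche conditions (NaBH4, CeCl3·7H2O, MeOH, −78 °C). Hydride attack anti to the C8–O bond should give the 8,9-syn alcohol, which comes back to the route at 22.

(3) Step 25. The hindered cyclic sulfone may ionise slowly, or the C1=C10 alkene may migrate or isomerise from cis to trans through the π-allyl complex. The fallback replaces the π-allyl hydride pathway by electron-transfer cleavage of the C–S bond. It sets out from 39, which is treated with sodium amalgam Na(Hg) and Na2HPO4 in MeOH/THF at −20 °C. This comes back directly at 40 and makes no new compound (F0).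

Further compounds
F1 | step 24 | (Z)-3-bromo-1-iodo-2-methylprop-1-ene | BrC/C(C)=C\I
F2 | step 24 | C2-alkylated sulfone acetal (29 carrying the (Z)-3-iodo-2-methylallyl group on C2; C2 epimers) | O=S(=O)(c6ccccc6)C(C/C(C)=C\I)/C=C(/CO[Si](c3ccccc3)(c4ccccc4)C(C)(C)C)[C@H](O[Si](C)(C)C(C)(C)C)[C@H]1O[C@@H](c5ccc(OC)cc5)OC[C@@H]1CCO[Si](C)(C)C(C)(C)C
F3 | step 24 | C6 primary alcohol with O8 PMB (from F2) | O=S(=O)(c6ccccc6)C(C/C(C)=C\I)/C=C(/CO[Si](c3ccccc3)(c4ccccc4)C(C)(C)C)[C@H](O[Si](C)(C)C(C)(C)C)[C@@H](OCc5ccc(OC)cc5)[C@@H](CCO[Si](C)(C)C(C)(C)C)CO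
F4 | step 24 | C6 aldehyde bearing the C5 vinyl iodide | O=S(=O)(c6ccccc6)C(C/C(C)=C\I)/C=C(/CO[Si](c3ccccc3)(c4ccccc4)C(C)(C)C)[C@H](O[Si](C)(C)C(C)(C)C)[C@@H](OCc5ccc(OC)cc5)[C@@H](CCO[Si](C)(C)C(C)(C)C)C=O
F5 | step 24 | macrocyclic C6 alcohol (SO2Ph on C2; C2 epimers) | O=S(=O)(c6ccccc6)C1/C=C(/CO[Si](c3ccccc3)(c4ccccc4)C(C)(C)C)[C@H](O[Si](C)(C)C(C)(C)C)[C@@H](OCc5ccc(OC)cc5)[C@@H](CCO[Si](C)(C)C(C)(C)C)[C@H](O)/C=C(/C)C1
F6 | step 12 | C9 epimer of 22 | c6ccccc6SC/C=C(/CO[Si](c3ccccc3)(c4ccccc4)C(C)(C)C)[C@@H](O)[C@H]1O[C@@H](c5ccc(OC)cc5)OC[C@@H]1CC=C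
F7 | step 12 | C9 enone | c6ccccc6SC/C=C(/CO[Si](c3ccccc3)(c4ccccc4)C(C)(C)C)C(=O)[C@H]1O[C@@H](c5ccc(OC)cc5)OC[C@@H]1CC=C
F0 | step 25 | none | none
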